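**Retrosynthetic overview**

1. Target, with germacrane locants: butanolide C12(=O)–O–C8 fused at C7/C8, exo-methylene C11=C13, (Z)-C9=C10 bearing methyl C14, carbinol C1, cis-oxirane C2–C3, carbinol C4 bearing methyl C15, C5H2, angelate on O6; configuration (1R,2R,3R,4R,6R,7R,8S).
2. Key disconnection C10–C1: an intramolecular Nozaki–Hiyama–Kishi addition of the (Z)-alkenyl iodide at C10 to the cis-epoxy aldehyde at C1 closes the ten-membered carbocycle last and creates C1 under control of the oxirane.
3. Enabling feature: C1 is a secondary allylic carbinol between the sp2 carbon C10 and the oxirane carbon C2, so it maps onto alkenyl-metal plus aldehyde; the three cis units (the (Z)-C9=C10 bond, the cis-fused butanolide at C7/C8, the cis-oxirane at C2/C3) fold the C1–C10 chain so that its ends meet.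
4. Earlier disconnections: C7–C8 with the lactone C–O bond (indium Barbier reaction of a Morita–Baylis–Hillman-derived (Z)-allylic bromide with (Z)-3-iodobut-2-enal; C6 relays to C7 and C8 in one event), C7–C11 (Morita–Baylis–Hillman), C4–C5 (chelation-controlled aldol of mesityl oxide with a cis-epoxy methyl ketone; the oxirane relays to C4). Absolute configuration comes from one Sharpless epoxidation (C2, C3) and one oxazaborolidine reduction (C6).
5. Order of ring formation: oxirane (step 2), butanolide (step 14), ten-membered carbocycle (step 19).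

Key step: step 19

Remark: the ester is read from the SMILES as the (Z)-2-methylbut-2-enoate (angelate) and the ring alkene as (9Z); (Z)-but-2-ene-1,4-diol, mesityl oxide, methyl acrylate, but-2-yn-1-ol and angelic acid are taken as commercial.

**Route**

Step 1
Reactants: 1 (Z)-but-2-ene-1,4-diol
Product: 2 (Z)-4-[(4-methoxybenzyl)oxy]but-2-en-1-ol
Conditions: NaH (1 equiv), THF/DMF, 0 °C; 4-methoxybenzyl chloride, Bu4NI (cat.), 0 °C to rt; diol in excess
Reagents that add atoms: 4-methoxybenzyl chloride, COc1ccc(CCl)cc1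
Why: Williamson ether synthesis on the mono-alkoxide of a symmetrical diol used in excess should stop at the mono-ether; no stereocenter is formed and the (Z) alkene is not touched.

Step 2
Reactants: 2 (Z)-4-[(4-methoxybenzyl)oxy]but-2-en-1-ol
Product: 3 [(2S,3R)-3-{[(4-methoxybenzyl)oxy]methyl}oxiran-2-yl]methanol
Conditions: Ti(OiPr)4 (10 mol %), L-(+)-diethyl tartrate (12 mol %), t-BuOOH, 4 Å molecular sieves, CH2Cl2, −20 °C
Reagents that add atoms: tert-butyl hydroperoxide, CC(C)(C)OO
Why: Sharpless asymmetric epoxidation: the titanium–L-(+)-tartrate complex binds the allylic hydroxyl and delivers the peroxide oxygen to one enantioface, which should set C2 and C3 of the target together, the cis relation following from the (Z) alkene.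

Step 3
Reactants: 3 [(2S,3R)-3-{[(4-methoxybenzyl)oxy]methyl}oxiran-2-yl]methanol
Product: 4 (2R,3R)-3-{[(4-methoxybenzyl)oxy]methyl}oxirane-2-carbaldehyde
Conditions: Dess–Martin periodinane, NaHCO3, CH2Cl2, 0 °C to rt
Reagents that add atoms: none
Why: Dess–Martin oxidation under buffered conditions should give the cis-epoxy aldehyde without opening or epimerising the oxirane.

Step 4
Reactants: 4 (2R,3R)-3-{[(4-methoxybenzyl)oxy]methyl}oxirane-2-carbaldehyde
Product: 5 1-[(2S,3R)-3-{[(4-methoxybenzyl)oxy]methyl}oxiran-2-yl]ethan-1-ol (both carbinol epimers)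
Conditions: MeMgBr, THF, −78 °C; aqueous work-up
Reagents that add atoms: methylmagnesium bromide, C[Mg]Br
Why: Grignard 1,2-addition to the aldehyde at low temperature is faster than oxirane opening; the new carbinol center is not controlled because it is removed in step 5.

Step 5
Reactants: 5 1-[(2S,3R)-3-{[(4-methoxybenzyl)oxy]methyl}oxiran-2-yl]ethan-1-ol
Product: 6 1-[(2R,3R)-3-{[(4-methoxybenzyl)oxy]methyl}oxiran-2-yl]ethan-1-one
Conditions: Dess–Martin periodinane, NaHCO3, CH2Cl2, rt
Reagents that add atoms: none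
Why: Dess–Martin oxidation of the secondary alcohol should give the cis-epoxy methyl ketone (C1–C4 and C15) with C2 and C3 unchanged.

Step 6
Reactants: 6 1-[(2R,3R)-3-{[(4-methoxybenzyl)oxy]methyl}oxiran-2-yl]ethan-1-one; 7 mesityl oxide
Product: 9 (6R)-6-hydroxy-6-[(2R,3R)-3-{[(4-methoxybenzyl)oxy]methyl}oxiran-2-yl]-2-methylhept-2-en-4-one, via lithium dienolate 8 (not isolated)
Conditions: LiN(iPr)2, THF, −78 °C (7 in excess); then 6, −78 °C; AcOH quench at −78 °C
Reagents that add atoms: none
Why: Chelation-controlled aldol addition (Cram chelate): lithium bridges the ketone and oxirane oxygens and the kinetic cross-conjugated enolate 8 attacks the carbonyl face turned away from C2 and its cis CH2OPMB group, which should set C4 as (R), the same facial sense that hydride reductions of cis-epoxy ketones show.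

Step 7
Reactants: 9 (6R)-6-hydroxy-6-[(2R,3R)-3-{[(4-methoxybenzyl)oxy]methyl}oxiran-2-yl]-2-methylhept-2-en-4-one
Product: 10 (4R,6R)-6-[(2R,3R)-3-{[(4-methoxybenzyl)oxy]methyl}oxiran-2-yl]-2-methylhept-2-ene-4,6-diol
Conditions: (S)-1-methyl-3,3-diphenyltetrahydro-1H,3H-pyrrolo[1,2-c][1,3,2]oxazaborole (20 mol %), catecholborane, toluene, −78 °C
Reagents that add atoms: none
Why: Corey–Bakshi–Shibata reduction: the catalyst binds the enone carbonyl anti to the alkenyl (large) substituent and delivers hydride from the coordinated borane to one face, which should set C6 as (R) under reagent control and turn material from the minor enantiomer of 3 into a separable diastereomer.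

Step 8
Reactants: 10 (4R,6R)-6-[(2R,3R)-3-{[(4-methoxybenzyl)oxy]methyl}oxiran-2-yl]-2-methylhept-2-ene-4,6-diol
Product: 11 bis(triethylsilyl) ether of 10 (OTES on C4 and C6)
Conditions: Et3SiOTf, 2,6-lutidine, CH2Cl2, −78 to −20 °C
Reagents that add atoms: triethylsilyl trifluoromethanesulfonate, CC[Si](CC)(CC)OS(=O)(=O)C(F)(F)F
Why: Silyl triflate with a hindered base silylates the secondary and the tertiary hydroxyl in one operation at a temperature where the oxirane is inert, and it removes the free C6 hydroxyl that could open the oxirane.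

Step 9
Reactants: 11 bis(triethylsilyl) ether of 10
Product: 13 (2R,4R)-4-[(2R,3R)-3-{[(4-methoxybenzyl)oxy]methyl}oxiran-2-yl]-2,4-bis[(triethylsilyl)oxy]pentanal, via ozonide 12 (not isolated)
Conditions: O3, CH2Cl2, −78 °C (stopped at first excess of ozone); then Me2S, −78 °C to rt
Reagents that add atoms: ozone, [O-][O+]=O
Why: Ozonolysis: the electron-rich trisubstituted alkene is the only C=C bond and reacts far faster than the anisyl ring, and reductive work-up of ozonide 12 should give the α-silyloxy aldehyde (C7) with C6 intact.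

Step 10
Reactants: 13 (2R,4R)-4-[(2R,3R)-3-{[(4-methoxybenzyl)oxy]methyl}oxiran-2-yl]-2,4-bis[(triethylsilyl)oxy]pentanal; 14 methyl acrylate
Product: 15 methyl (4R,6R)-3-hydroxy-6-[(2R,3R)-3-{[(4-methoxybenzyl)oxy]methyl}oxiran-2-yl]-2-methylidene-4,6-bis[(triethylsilyl)oxy]heptanoate (both C7 carbinol epimers)
Conditions: methyl acrylate (excess), 1,4-diazabicyclo[2.2.2]octane (1 equiv), MeOH (trace), rt
Reagents that add atoms: none
Why: Morita–Baylis–Hillman reaction: the amine adds to the acrylate and the resulting enolate adds to the activated α-silyloxy aldehyde to forge C7–C11; the new carbinol center is of no consequence because it is lost in step 11.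

Step 11
Reactants: 15 Morita–Baylis–Hillman adduct
Product: 16 methyl (2Z,4R,6R)-2-(bromomethyl)-6-[(2R,3R)-3-{[(4-methoxybenzyl)oxy]methyl}oxiran-2-yl]-4,6-bis[(triethylsilyl)oxy]hept-2-enoate
Conditions: N-bromosuccinimide, Me2S, CH2Cl2, 0 °C to rt
Reagents that add atoms: N-bromosuccinimide, O=C1CCC(=O)N1Br
Why: SN2' bromination (Corey–Kim-type activation of the allylic hydroxyl as an alkoxysulfonium ion, bromide attack at C13) should give the thermodynamically favoured (Z)-2-(bromomethyl)alk-2-enoate with C6 cis to CH2Br.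

Step 12
Reactants: 17 but-2-yn-1-ol
Product: 19 (Z)-3-iodobut-2-en-1-ol, via sodium alkenylalanate 18 (not isolated)
Conditions: NaAlH2(OCH2CH2OMe)2, THF, 0 °C to rt; EtOAc; then I2, THF, −78 °C
Reagents that add atoms: iodine, II
Why: Hydroxyl-directed trans-hydroalumination gives the cyclic alkenylalanate 18 with aluminium on C10 cis to the carbinol carbon, and iodinolysis with retention should give only the (Z)-iodide.

Step 13
Reactants: 19 (Z)-3-iodobut-2-en-1-ol
Product: 20 (Z)-3-iodobut-2-enal
Conditions: MnO2 (activated, excess), CH2Cl2, rt, dark; used at once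
Reagents that add atoms: none
Why: Allylic oxidation with MnO2 is neutral and should give the (Z)-enal (C8–C10, C14) without isomerisation when light and acid are excluded.

Step 14
Reactants: 16 (Z)-allylic bromide; 20 (Z)-3-iodobut-2-enal
Product: 23 iodoalkenyl cis-butanolide (OTES on C6 and C4; OPMB on C1), via allylindium dibromide 21 (not isolated), via hydroxy ester 22 (not isolated)
Conditions: In powder, THF/H2O 1:1, rt; then pyridinium p-toluenesulfonate (cat.), toluene, 50 °C
Reagents that add atoms: none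
Why: Barbier allylation through a Zimmerman–Traxler chair followed by acid-catalysed lactonization (Dreiding–Schmidt α-methylene lactone synthesis): in 21 C6 is cis to the CH2–In carbon and so axial, which should give the syn adduct and hence the cis lactone (C7, C8), while C6 relays to C7 through allylic 1,3-strain (C6–H in the alkene plane, aldehyde anti to the bulky C5 branch, OTES outside), and the poor leaving group OTES disfavours 1,4-elimination.

Step 15
Reactants: 23 iodoalkenyl cis-butanolide
Product: 24 C6 alcohol (OTES on C4 retained)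
Conditions: HF·pyridine, pyridine, THF, 0 °C, monitored
Reagents that add atoms: none
Why: Buffered fluoride desilylation cleaves the secondary triethylsilyl ether much faster than the hindered tertiary one, and the weakly acidic medium avoids translactonisation and oxirane opening by the freed C6 hydroxyl.

Step 16
Reactants: 24 C6 alcohol; 25 angelic acid
Product: 27 C6 angelate, via mixed anhydride 26 (not isolated)
Conditions: 25, 2,4,6-trichlorobenzoyl chloride, Et3N, toluene, rt; then 24, toluene, 80 °C
Reagents that add atoms: none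
Why: Yamaguchi esterification through mixed anhydride 26 without a nucleophilic amine catalyst acylates the secondary alcohol and avoids (Z)-to-(E) isomerisation of the angelate to the tiglate; C6 keeps its configuration.

Step 17
Reactants: 27 C6 angelate
Product: 28 C1 primary alcohol
Conditions: DDQ, CH2Cl2/pH 7 phosphate buffer, 0 °C
Reagents that add atoms: none
Why: Oxidative cleavage of the p-methoxybenzyl ether by DDQ (hydride abstraction, hydrolysis of the oxocarbenium ion) is neutral and should leave silyl ether, oxirane, lactone, angelate and alkenyl iodide untouched.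

Step 18
Reactants: 28 C1 primary alcohol
Product: 29 seco-aldehyde (C1 aldehyde, C10 iodide)
Conditions: Dess–Martin periodinane, NaHCO3, CH2Cl2, 0 °C
Reagents that add atoms: none
Why: Dess–Martin oxidation of the primary epoxy alcohol should give the cis-epoxy aldehyde, which cannot close to a lactol because O4 is silylated.

Step 19
Reactants: 29 seco-aldehyde
Product: 31 macrocyclic C1 alcohol (OTES on C4), via alkenylchromium dichloride 30 (not isolated)
Conditions: CrCl2 (15 equiv), NiCl2 (0.15 equiv), degassed DMSO, rt, slow addition of 29 to a final 0.002 M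
Reagents that add atoms: none
Why: Nozaki–Hiyama–Kishi reaction: zerovalent nickel (formed from NiCl2 by CrCl2) inserts into the C10–I bond with retention of the (Z) geometry, transmetalation gives the trivalent alkenylchromium 30, and this adds to the aldehyde C1 and to no other carbonyl group (lactone, angelate and enoate are inert to organochromium reagents). The closest known reaction type is the chromium/nickel-mediated ring closure of (Z)-alkenyl iodides onto aldehydes, which is established for nine- and ten-membered rings and tolerates oxiranes, esters and silyl ethers. The ten-membered carbocycle closes in the 10-exo-trig mode (the C1=O bond lies outside the new ring); lactone and oxirane are already in place and, with the (Z)-C9=C10 bond, act as cis turn elements that hold C10 near C1, so high dilution should suffice against oligomerisation. The one new stereocenter, C1, is controlled by the neighbouring oxirane: in the Felkin–Anh transition state the C2–O bond is anti to the incoming alkenyl group, C3 lies next to the carbonyl oxygen and the nucleophile passes the small C2–H, the face of the oxirane ring being closed by the cis C4 substituent, which should give the anti (erythro) epoxy alcohol, that is (1R). The step needs chemoselectivity, retention of alkene geometry and 1,2-induction; these are secured by the organochromium reagent, by the configurational stability of alkenylchromium species and by the α-oxirane, and the strongly coordinating DMSO suppresses a chelated, syn-selective pathway.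

Step 20
Reactants: 31 macrocyclic C1 alcohol (OTES on C4)
Product: 32 target, (1R,2R,3R,4R,6R,7R,8S,9Z)-6-angeloyloxy-2,3-epoxy-1,4-dihydroxygermacra-9,11(13)-dien-12,8-olide
Conditions: HF·pyridine, pyridine, THF, 0 °C to rt
Reagents that add atoms: none
Why: Buffered fluoride cleavage of the tertiary triethylsilyl ether should free the C4 hydroxyl without touching the epoxy alcohol, the α-methylene lactone or the angelate.

**Compound list** (locants and descriptors of the larger intermediates refer to the germacrane numbering of the target; the spatial arrangement at each center is that of the target)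

1 | (Z)-but-2-ene-1,4-diol | OC/C=C\CO | starting material
2 | (Z)-4-[(4-methoxybenzyl)oxy]but-2-en-1-ol | OC/C=C\COCc1ccc(OC)cc1 | intermediate
3 | [(2S,3R)-3-{[(4-methoxybenzyl)oxy]methyl}oxiran-2-yl]methanol (cis-epoxide) | OC[C@@H]1O[C@@H]1COCc1ccc(OC)cc1 | intermediate
4 | (2R,3R)-3-{[(4-methoxybenzyl)oxy]methyl}oxirane-2-carbaldehyde | O=C[C@@H]1O[C@@H]1COCc1ccc(OC)cc1 | intermediate
5 | 1-[(2S,3R)-3-{[(4-methoxybenzyl)oxy]methyl}oxiran-2-yl]ethan-1-ol, both carbinol epimers | CC(O)[C@@H]1O[C@@H]1COCc1ccc(OC)cc1 | intermediate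
6 | 1-[(2R,3R)-3-{[(4-methoxybenzyl)oxy]methyl}oxiran-2-yl]ethan-1-one | CC(=O)[C@@H]1O[C@@H]1COCc1ccc(OC)cc1 | intermediate
7 | mesityl oxide (4-methylpent-3-en-2-one) | CC(C)=CC(C)=O | starting material
8 | lithium 4-methylpenta-1,3-dien-2-olate | [Li+].[O-]C(=C)C=C(C)C | intermediate (not isolated)
9 | (6R)-6-hydroxy-6-[(2R,3R)-3-{[(4-methoxybenzyl)oxy]methyl}oxiran-2-yl]-2-methylhept-2-en-4-one | CC(C)=CC(=O)C[C@@](C)(O)[C@@H]1O[C@@H]1COCc1ccc(OC)cc1 | intermediate
10 | (4R,6R)-6-[(2R,3R)-3-{[(4-methoxybenzyl)oxy]methyl}oxiran-2-yl]-2-methylhept-2-ene-4,6-diol | CC(C)=C[C@H](O)C[C@@](C)(O)[C@@H]1O[C@@H]1COCc1ccc(OC)cc1 | intermediate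
11 | bis(triethylsilyl) ether of 10 (2R,3R,4R,6R) | CC(C)=C[C@H](O[Si](CC)(CC)CC)C[C@@](C)(O[Si](CC)(CC)CC)[C@@H]1O[C@@H]1COCc1ccc(OC)cc1 | intermediate
12 | ozonide of 11 (3,3-dimethyl-1,2,4-trioxolane carrying the C6–C1 chain at its C5; mixture at the trioxolane carbon) | CC1(C)OOC(O1)[C@H](O[Si](CC)(CC)CC)C[C@@](C)(O[Si](CC)(CC)CC)[C@@H]1O[C@@H]1COCc1ccc(OC)cc1 | intermediate (not isolated)
13 | (2R,4R)-4-[(2R,3R)-3-{[(4-methoxybenzyl)oxy]methyl}oxiran-2-yl]-2,4-bis[(triethylsilyl)oxy]pentanal | O=C[C@H](O[Si](CC)(CC)CC)C[C@@](C)(O[Si](CC)(CC)CC)[C@@H]1O[C@@H]1COCc1ccc(OC)cc1 | intermediate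
14 | methyl acrylate | C=CC(=O)OC | starting material
15 | methyl (4R,6R)-3-hydroxy-6-[(2R,3R)-3-{[(4-methoxybenzyl)oxy]methyl}oxiran-2-yl]-2-methylidene-4,6-bis[(triethylsilyl)oxy]heptanoate, both C3 epimers | COC(=O)C(=C)C(O)[C@H](O[Si](CC)(CC)CC)C[C@@](C)(O[Si](CC)(CC)CC)[C@@H]1O[C@@H]1COCc1ccc(OC)cc1 | intermediate
16 | methyl (2Z,4R,6R)-2-(bromomethyl)-6-[(2R,3R)-3-{[(4-methoxybenzyl)oxy]methyl}oxiran-2-yl]-4,6-bis[(triethylsilyl)oxy]hept-2-enoate | COC(=O)/C(CBr)=C/[C@H](O[Si](CC)(CC)CC)C[C@@](C)(O[Si](CC)(CC)CC)[C@@H]1O[C@@H]1COCc1ccc(OC)cc1 | intermediate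
17 | but-2-yn-1-ol | CC#CCO | starting material
18 | sodium alkenylalanate (2,5-dihydro-1,2-oxaalumol-2-uide with two 2-methoxyethoxy ligands, methyl on the ring carbon bonded to Al) | [Na+].CC1=CCO[Al-]1(OCCOC)OCCOC | intermediate (not isolated)
19 | (Z)-3-iodobut-2-en-1-ol | C/C(I)=C/CO | intermediate
20 | (Z)-3-iodobut-2-enal | O=C/C=C(/C)I | intermediate
21 | allylindium dibromide from 16 (trivalent indium; the organoindium sesquibromide drawn in its simplest form) | COC(=O)/C(C[In](Br)Br)=C/[C@H](O[Si](CC)(CC)CC)C[C@@](C)(O[Si](CC)(CC)CC)[C@@H]1O[C@@H]1COCc1ccc(OC)cc1 | intermediate (not isolated)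
22 | hydroxy ester: methyl 2-methylidene ester with C8–OH carrying the (Z)-2-iodoprop-1-enyl group and C7 carrying the C6–C1 chain (OTES on C6 and C4, cis-2,3-epoxide, OPMB on C1); 2R,3R,4R,6R,7S,8R | COC(=O)C(=C)[C@@H]([C@@H](O)/C=C(/C)I)[C@H](O[Si](CC)(CC)CC)C[C@@](C)(O[Si](CC)(CC)CC)[C@@H]1O[C@@H]1COCc1ccc(OC)cc1 | intermediate (not isolated)
23 | cis-4,5-disubstituted 3-methylidenedihydrofuran-2(3H)-one: (Z)-2-iodoprop-1-enyl on C8, C6–C1 chain on C7 (OTES on C6 and C4, cis-2,3-epoxide, OPMB on C1); 2R,3R,4R,6R,7S,8R | C=C1C(=O)O[C@@H](/C=C(/C)I)[C@H]1[C@H](O[Si](CC)(CC)CC)C[C@@](C)(O[Si](CC)(CC)CC)[C@@H]2O[C@@H]2COCc2ccc(OC)cc2 | intermediate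
24 | as 23 with free C6–OH; 2R,3R,4R,6R,7R,8R | C=C1C(=O)O[C@@H](/C=C(/C)I)[C@H]1[C@H](O)C[C@@](C)(O[Si](CC)(CC)CC)[C@@H]2O[C@@H]2COCc2ccc(OC)cc2 | intermediate
25 | angelic acid, (Z)-2-methylbut-2-enoic acid | C/C=C(/C)C(=O)O | starting material
26 | angelic 2,4,6-trichlorobenzoic anhydride | C/C=C(/C)C(=O)OC(=O)c1c(Cl)cc(Cl)cc1Cl | intermediate (not isolated)
27 | as 24 with the C6 angelate; 2R,3R,4R,6R,7R,8R | C=C1C(=O)O[C@@H](/C=C(/C)I)[C@H]1[C@H](OC(=O)/C(C)=C\C)C[C@@](C)(O[Si](CC)(CC)CC)[C@@H]2O[C@@H]2COCc2ccc(OC)cc2 | intermediate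
28 | as 27 with free C1–OH (primary epoxy alcohol) | C=C1C(=O)O[C@@H](/C=C(/C)I)[C@H]1[C@H](OC(=O)/C(C)=C\C)C[C@@](C)(O[Si](CC)(CC)CC)[C@@H]2O[C@@H]2CO | intermediate
29 | seco-aldehyde: C1 aldehyde on the cis-oxirane, OTES on C4, C6 angelate, cis-butanolide, (Z)-C10 iodide; 2S,3R,4R,6R,7R,8R | C=C1C(=O)O[C@@H](/C=C(/C)I)[C@H]1[C@H](OC(=O)/C(C)=C\C)C[C@@](C)(O[Si](CC)(CC)CC)[C@@H]2O[C@@H]2C=O | intermediate
30 | alkenylchromium dichloride from 29 (trivalent chromium on C10) | C=C1C(=O)O[C@@H](/C=C(/C)[Cr](Cl)Cl)[C@H]1[C@H](OC(=O)/C(C)=C\C)C[C@@](C)(O[Si](CC)(CC)CC)[C@@H]2O[C@@H]2C=O | intermediate (not isolated)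
31 | 4-O-triethylsilyl ether of the target; 1R,2R,3R,4R,6R,7R,8S,9Z | C=C1C(=O)O[C@H]2/C=C(/C)[C@@H](O)[C@H]3O[C@H]3[C@](C)(O[Si](CC)(CC)CC)C[C@@H](OC(=O)/C(C)=C\C)[C@@H]12 | intermediate
32 | (1R,2R,3R,4R,6R,7R,8S,9Z)-6-angeloyloxy-2,3-epoxy-1,4-dihydroxygermacra-9,11(13)-dien-12,8-olide | C=C1C(=O)O[C@H]2/C=C(/C)[C@@H](O)[C@H]3O[C@H]3[C@](C)(O)C[C@@H](OC(=O)/C(C)=C\C)[C@@H]12 | target

**Step count and risks**

Total step count: 20. Longest linear sequence: 18 (steps 1–11 and 14–20; steps 12 and 13 make aldehyde 20).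

Steps most likely to fail:

1. Step 19. The facial selectivity of the addition to C1 may be eroded or reversed by the conformational demands of the ten-membered transition state, even if dilution keeps oligomerisation down. The fallback sets C1 by ketone reduction instead of carbonyl addition. It sets out from 29: the cyclization is run as in step 19 and the mixture of 31 and the C1-epimeric macrocyclic alcohol F1 is oxidised with Dess–Martin periodinane to the macrocyclic epoxy enone F2. F2 is reduced with Zn(BH4)2 in Et2O at −20 °C, where zinc is chelated between the ketone and oxirane oxygens and hydride enters from the face away from C3. This should give the anti epoxy alcohol and comes back to the route at 31.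

2. Step 14. The aldehyde may approach C7 anti to the C6 silyloxy group instead of anti to the C5 branch, which would give the cis lactone epimeric at both C7 and C8. The fallback runs the sequence in the C6-epimeric series, in which that same preference gives the natural C7 and C8, and corrects C6 at the end by substitution with inversion. It sets out from 9:
   - reduction with the (R)-configured oxazaborolidine and catecholborane gives the 6-epi diol F3;
   - Et3SiOTf/2,6-lutidine gives the bis-silyl ether F4;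
   - ozonolysis through the ozonide F5 gives the aldehyde F6;
   - the Morita–Baylis–Hillman reaction gives the adduct F7;
   - N-bromosuccinimide/Me2S gives the (Z)-allylic bromide F8;
   - indium with 20, through the allylindium dibromide F9 and the hydroxy ester F10, gives the 6-epi lactone F11;
   - HF·pyridine gives the 6-epi alcohol F12;
   - Mitsunobu esterification of F12 with angelic acid 25 (PPh3, diisopropyl azodicarboxylate, THF) inverts C6 and comes back to the route at 27.

3. Step 6. Proton transfer between the enolate and the methyl ketone, retro-aldol cleavage of the tertiary aldolate, or incomplete lithium chelation may limit conversion or the selectivity at C4. The fallback builds the same bond by Grignard allylation and sets out from 6: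
   - allylmagnesium bromide in Et2O at −78 °C (magnesium chelate, attack anti to C2) gives the homoallylic tertiary alcohol F13;
   - ozonolysis through the ozonide F14 (Me2S work-up) gives the β-hydroxy aldehyde F15;
   - 2-methylprop-1-enylmagnesium bromide gives the allylic alcohol F16 as both C6 epimers;
   - MnO2 oxidises the allylic hydroxyl only and comes back to the route at 9.

Further compounds
F1 | step 19 | C1 epimer of 31 (1S) | C=C1C(=O)O[C@H]2/C=C(/C)[C@H](O)[C@H]3O[C@H]3[C@](C)(O[Si](CC)(CC)CC)C[C@@H](OC(=O)/C(C)=C\C)[C@@H]12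
F2 | step 19 | macrocyclic epoxy enone (C1 ketone of 31) | C=C1C(=O)O[C@H]2/C=C(/C)C(=O)[C@H]3O[C@H]3[C@](C)(O[Si](CC)(CC)CC)C[C@@H](OC(=O)/C(C)=C\C)[C@@H]12
F3 | step 14 | C6 epimer of diol 10 | CC(C)=C[C@@H](O)C[C@@](C)(O)[C@@H]1O[C@@H]1COCc1ccc(OC)cc1
F4 | step 14 | C6 epimer of bis-silyl ether 11 | CC(C)=C[C@@H](O[Si](CC)(CC)CC)C[C@@](C)(O[Si](CC)(CC)CC)[C@@H]1O[C@@H]1COCc1ccc(OC)cc1
F5 | step 14 | ozonide of F4 | CC1(C)OOC(O1)[C@@H](O[Si](CC)(CC)CC)C[C@@](C)(O[Si](CC)(CC)CC)[C@@H]1O[C@@H]1COCc1ccc(OC)cc1
F6 | step 14 | C6 epimer of aldehyde 13 | O=C[C@@H](O[Si](CC)(CC)CC)C[C@@](C)(O[Si](CC)(CC)CC)[C@@H]1O[C@@H]1COCc1ccc(OC)cc1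
F7 | step 14 | C6 epimer of adduct 15 | COC(=O)C(=C)C(O)[C@@H](O[Si](CC)(CC)CC)C[C@@](C)(O[Si](CC)(CC)CC)[C@@H]1O[C@@H]1COCc1ccc(OC)cc1
F8 | step 14 | C6 epimer of bromide 16 | COC(=O)/C(CBr)=C/[C@@H](O[Si](CC)(CC)CC)C[C@@](C)(O[Si](CC)(CC)CC)[C@@H]1O[C@@H]1COCc1ccc(OC)cc1
F9 | step 14 | allylindium dibromide from F8 | COC(=O)/C(C[In](Br)Br)=C/[C@@H](O[Si](CC)(CC)CC)C[C@@](C)(O[Si](CC)(CC)CC)[C@@H]1O[C@@H]1COCc1ccc(OC)cc1
F10 | step 14 | C6 epimer of hydroxy ester 22 | COC(=O)C(=C)[C@@H]([C@@H](O)/C=C(/C)I)[C@@H](O[Si](CC)(CC)CC)C[C@@](C)(O[Si](CC)(CC)CC)[C@@H]1O[C@@H]1COCc1ccc(OC)cc1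
F11 | step 14 | C6 epimer of lactone 23 | C=C1C(=O)O[C@@H](/C=C(/C)I)[C@H]1[C@@H](O[Si](CC)(CC)CC)C[C@@](C)(O[Si](CC)(CC)CC)[C@@H]2O[C@@H]2COCc2ccc(OC)cc2
F12 | step 14 | C6 epimer of alcohol 24 | C=C1C(=O)O[C@@H](/C=C(/C)I)[C@H]1[C@@H](O)C[C@@](C)(O[Si](CC)(CC)CC)[C@@H]2O[C@@H]2COCc2ccc(OC)cc2
F13 | step 6 | (2R)-2-[(2R,3R)-3-{[(4-methoxybenzyl)oxy]methyl}oxiran-2-yl]pent-4-en-2-ol | C=CC[C@@](C)(O)[C@@H]1O[C@@H]1COCc1ccc(OC)cc1
F14 | step 6 | ozonide of F13 | C1OOC(O1)C[C@@](C)(O)[C@@H]1O[C@@H]1COCc1ccc(OC)cc1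
F15 | step 6 | (3R)-3-hydroxy-3-[(2R,3R)-3-{[(4-methoxybenzyl)oxy]methyl}oxiran-2-yl]butanal | O=CC[C@@](C)(O)[C@@H]1O[C@@H]1COCc1ccc(OC)cc1
F16 | step 6 | 6-[(2R,3R)-3-{[(4-methoxybenzyl)oxy]methyl}oxiran-2-yl]-2-methylhept-2-ene-4,6-diol, (6R) and both C4 epimers | CC(C)=CC(O)C[C@@](C)(O)[C@@H]1O[C@@H]1COCc1ccc(OC)cc1
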